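**Retrosynthetic overview**
1. The last bond made is the allylic C7–O(alkyl) bond. The target comes from the trans-7-chloro-6-angelate of the bicyclic enone and silver (2R,3R)-epoxyangelate, by substitution with retention through the angelate-derived dioxolanylium ion.
2. The C2 ketone comes from allylic CH2 oxidation. Ring B (seven-membered) comes from ring-closing metathesis at C8=C9 and is the only ring built; ring A (six-membered) is bought.
3. The C6–C7 bond and both heteroatom-bearing stereocentres come from a reagent-controlled (Z)-γ-chloroallylboration of a neopentyl aldehyde, followed by angeloylation of C6–OH.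
4. The C4a–C5 bond, the quaternary C5 and the cis ring fusion come from an Ireland–Claisen rearrangement of the isobutyrate of (1S,4R)-p-mentha-2,8-dien-1-ol, which supplies ring A and C9a from the chiral pool.
5. (2R,3R)-Epoxyangelic acid comes from Sharpless epoxidation of angelyl alcohol, made from the same angelic acid that supplies the C6 ester.

Assumption: locants follow the benzo[7]annulene (himachalane) skeleton. C2 is the ketone, C3=C4 the enone alkene, C4a/C9a the cis ring fusion, C5 the CMe2 carbon, C6 the angelate carbon, C7 the epoxyangelate carbon and C8=C9 the ring B alkene. The target is read as (4aS,6R,7R,9aR), with a trans 6,7-diester, a Z angelate and a (2R,3R)-epoxyangelate. No protecting groups are used.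

Step 1
Reactants: 1 (1S,4R)-1-methyl-4-(prop-1-en-2-yl)cyclohex-2-en-1-ol; 2 isobutyric anhydride
Product: 3 (1S,4R)-1-methyl-4-(prop-1-en-2-yl)cyclohex-2-en-1-yl 2-methylpropanoate
Conditions: Et3N, DMAP (0.2 equiv), CH2Cl2, rt, 24 h
Reagents that add atoms: none
Why: DMAP-catalysed acyl transfer esterifies the tertiary allylic alcohol under basic conditions, so the allylic C–O bond cannot ionise and no stereocentre is touched.

Step 2
Reactants: 3 (1S,4R)-1-methyl-4-(prop-1-en-2-yl)cyclohex-2-en-1-yl 2-methylpropanoate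
Product: 6 2-methyl-2-[(1S,6R)-3-methyl-6-(prop-1-en-2-yl)cyclohex-2-en-1-yl]propanal, via silyl ketene acetal 4 (not isolated), via trimethylsilyl ester 5 (not isolated)
Conditions: LiN(i-Pr)2, Me3SiCl, THF, −78 °C → 50 °C; evaporate; i-Bu2AlH, CH2Cl2, −78 °C; aq. potassium sodium tartrate
Reagents that add atoms: none
Why: Ireland–Claisen rearrangement, in which the ketene acetal reaches the ring alkene only from the face carrying the C–O bond (also the isopropenyl face), so the suprafacial [3,3] shift sets C4a cis to C9a, builds the quaternary C5 and moves the alkene to C3=C4, after which the hindered silyl ester takes up a single hydride because its aluminium acetal survives at −78 °C (partial reduction of a silyl ester).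

Step 3
Reactants: 6 2-methyl-2-[(1S,6R)-3-methyl-6-(prop-1-en-2-yl)cyclohex-2-en-1-yl]propanal; 7 allyl chloride
Product: 10 (3R,4R)-4-chloro-2-methyl-2-[(1S,6R)-3-methyl-6-(prop-1-en-2-yl)cyclohex-2-en-1-yl]hex-5-en-3-ol, via chloroallylborane 8 (not isolated), via borinate 9 (not isolated)
Conditions: 7, LiN(c-C6H11)2, (−)-Ipc2BOMe, Et2O, −95 °C; BF3·OEt2 (1.3 equiv); then 6, −95 → −78 °C; HOCH2CH2NH2, rt
Reagents that add atoms: none
Why: Asymmetric (Z)-γ-chloroallylboration through a chair Zimmerman–Traxler transition state, in which the Z geometry of 8 gives the syn chlorohydrin and the isopinocampheyl groups from (+)-α-pinene select the aldehyde face leading to the (R)-carbinol, so C6 and C7 are set under reagent control, and BF3 is consumed before 6 is added so the aldehyde cannot close onto the isopropenyl group by a carbonyl-ene reaction.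

Step 4
Reactants: 10 (3R,4R)-4-chloro-2-methyl-2-[(1S,6R)-3-methyl-6-(prop-1-en-2-yl)cyclohex-2-en-1-yl]hex-5-en-3-ol; 11 angelic acid
Product: 13 (3R,4R)-4-chloro-2-methyl-2-[(1S,6R)-3-methyl-6-(prop-1-en-2-yl)cyclohex-2-en-1-yl]hex-5-en-3-yl (Z)-2-methylbut-2-enoate, via mixed anhydride 12 (not isolated)
Conditions: 11, 2,4,6-Cl3C6H2COCl, Et3N, toluene, rt; then 10, 80 °C
Reagents that add atoms: none
Why: Yamaguchi-type mixed-anhydride esterification without DMAP is the standard way to put angelic acid on a hindered alcohol without Z-to-E isomerisation, the weakly basic medium does not close the chlorohydrin, and no stereocentre changes.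

Step 5
Reactants: 13 (3R,4R)-4-chloro-2-methyl-2-[(1S,6R)-3-methyl-6-(prop-1-en-2-yl)cyclohex-2-en-1-yl]hex-5-en-3-yl (Z)-2-methylbut-2-enoate
Product: 14 (4aS,6R,7R,9aR)-7-chloro-3,5,5,9-tetramethyl-2,4a,5,6,7,9a-hexahydro-1H-benzo[7]annulen-6-yl (Z)-2-methylbut-2-enoate
Conditions: second-generation Hoveyda–Grubbs catalyst (7 mol %), toluene (2 mM), 80 °C, Ar sparge
Reagents that add atoms: none
Why: Ring-closing metathesis, in which the catalyst loads on the only monosubstituted alkene and closes onto the isopropenyl group, helped by the cis-1,2 arrangement on ring A and the gem-dimethyl effect, while the ring A alkene and the electron-poor angelate stay inert and the ring enforces the Z alkene.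

Step 6
Reactants: 14 (4aS,6R,7R,9aR)-7-chloro-3,5,5,9-tetramethyl-2,4a,5,6,7,9a-hexahydro-1H-benzo[7]annulen-6-yl (Z)-2-methylbut-2-enoate
Product: 15 (4aS,6R,7R,9aR)-7-chloro-3,5,5,9-tetramethyl-2-oxo-2,4a,5,6,7,9a-hexahydro-1H-benzo[7]annulen-6-yl (Z)-2-methylbut-2-enoate
Conditions: CrO3, 3,5-dimethylpyrazole, CH2Cl2, −20 °C
Reagents that add atoms: chromium trioxide, O=[Cr](=O)=O
Why: Allylic oxidation with the CrO3–3,5-dimethylpyrazole complex attacks the more electron-rich C3=C4 alkene, whose only allylic methylene is C2 (C4a is tertiary and shielded by C5), while C8=C9 is deactivated by the allylic chloride and no stereocentre is touched.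

Step 7
Reactants: 11 angelic acid
Product: 16 (Z)-2-methylbut-2-en-1-ol
Conditions: LiAlH4, Et2O, 0 °C → rt
Reagents that add atoms: none
Why: Hydride reduction of the carboxylic acid gives the allylic alcohol without reducing or isomerising the trisubstituted Z alkene.

Step 8
Reactants: 16 (Z)-2-methylbut-2-en-1-ol
Product: 17 [(2S,3R)-2,3-dimethyloxiran-2-yl]methanol
Conditions: Ti(Oi-Pr)4 (10 mol %), L-(+)-diethyl tartrate (12 mol %), t-BuOOH, 4 Å MS, CH2Cl2, −20 °C
Reagents that add atoms: tert-butyl hydroperoxide, CC(C)(C)OO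
Why: Sharpless asymmetric epoxidation with L-(+)-diethyl tartrate delivers oxygen to the face that gives the (2S,3R)-epoxy alcohol (the same sense as for nerol), and syn addition keeps the two methyl groups trans as in the Z alkene.

Step 9
Reactants: 17 [(2S,3R)-2,3-dimethyloxiran-2-yl]methanol
Product: 18 (2R,3R)-2,3-dimethyloxirane-2-carboxylic acid
Conditions: RuCl3 (2 mol %), NaIO4, MeCN/EtOAc/H2O, 0 °C → rt
Reagents that add atoms: sodium periodate, [Na+].[O-]I(=O)(=O)=O
Why: RuO4-catalysed oxidation takes the primary alcohol to the acid without opening the epoxide, and the stereocentres are untouched (C2 changes its descriptor from S to R only because the priority order changes).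

Step 10
Reactants: 15 (4aS,6R,7R,9aR)-7-chloro-3,5,5,9-tetramethyl-2-oxo-2,4a,5,6,7,9a-hexahydro-1H-benzo[7]annulen-6-yl (Z)-2-methylbut-2-enoate; 18 (2R,3R)-2,3-dimethyloxirane-2-carboxylic acid
Product: 21 (4aS,6R,7R,9aR)-3,5,5,9-tetramethyl-6-{[(Z)-2-methylbut-2-enoyl]oxy}-2-oxo-2,4a,5,6,7,9a-hexahydro-1H-benzo[7]annulen-7-yl (2R,3R)-2,3-dimethyloxirane-2-carboxylate, via silver carboxylate 19 (not isolated), via dioxolanylium ion 20 (not isolated)
Conditions: 18, Ag2O, 4 Å MS, toluene, rt, dark; then 15, AgOSO2CF3 (10 mol %), −20 °C → rt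
Reagents that add atoms: none
Why: Proposed new method: monovalent silver pulls off the allylic chloride of 15 while the trans-vicinal angelate carbonyl closes from the opposite face to give the cis-fused 2-alkenyl-1,3-dioxolan-2-ylium ion 20 (first inversion at C7), and the epoxyangelate counter-ion opens 20 by SN2 attack at the allylic C7 (second inversion), so the C7–O bond forms with net retention, trans to the C6 angelate, and no free hydroxyl ever exists that would let the two acyl groups migrate; attack at C6 is blocked by the quaternary C5, SN2′ attack at C9 by full substitution, and the sieves keep out the water that would hydrolyse 20; the closest known reaction types are the second stage of the Prévost reaction (one carboxylate used twice) and 1,2-trans Koenigs–Knorr couplings with neighbouring-acyl participation, neither of which has been used to place two different acyl groups on a carbocyclic allylic trans-diol.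

**Compound list**
1 | (1S,4R)-1-methyl-4-(prop-1-en-2-yl)cyclohex-2-en-1-ol, (+)-p-mentha-2,8-dien-1-ol, OH and isopropenyl on the same ring face | C=C(C)[C@@H]1CC[C@](C)(O)C=C1 | starting material
2 | 2-methylpropanoic anhydride (isobutyric anhydride) | CC(C)C(=O)OC(=O)C(C)C | starting material
3 | (1S,4R)-1-methyl-4-(prop-1-en-2-yl)cyclohex-2-en-1-yl 2-methylpropanoate | C=C(C)[C@@H]1CC[C@](C)(OC(=O)C(C)C)C=C1 | intermediate
4 | trimethylsilyl ketene acetal of 3, formed in situ | C=C(C)[C@@H]1CC[C@](C)(OC(O[Si](C)(C)C)=C(C)C)C=C1 | intermediate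
5 | trimethylsilyl 2-methyl-2-[(1S,6R)-3-methyl-6-(prop-1-en-2-yl)cyclohex-2-en-1-yl]propanoate, formed in situ | C=C(C)[C@@H]1CCC(C)=C[C@@H]1C(C)(C)C(=O)O[Si](C)(C)C | intermediate
6 | 2-methyl-2-[(1S,6R)-3-methyl-6-(prop-1-en-2-yl)cyclohex-2-en-1-yl]propanal, side chain and isopropenyl cis | C=C(C)[C@@H]1CCC(C)=C[C@@H]1C(C)(C)C=O | intermediate
7 | 3-chloroprop-1-ene (allyl chloride) | C=CCCl | starting material
8 | [(Z)-3-chloroprop-2-en-1-yl]bis(isopinocampheyl)borane, Ipc from (+)-α-pinene, formed in situ | Cl/C=C\CB([C@@H]1C[C@@H]2C[C@H]([C@H]1C)C2(C)C)[C@@H]1C[C@@H]2C[C@H]([C@H]1C)C2(C)C | intermediate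
9 | bis(isopinocampheyl)borinate ester of 10, formed in situ | B([C@@H]1C[C@@H]2C[C@H]([C@H]1C)C2(C)C)([C@@H]1C[C@@H]2C[C@H]([C@H]1C)C2(C)C)O[C@@H]([C@H](Cl)C=C)C(C)(C)[C@H]1C=C(C)CC[C@H]1C(C)=C | intermediate
10 | (3R,4R)-4-chloro-2-methyl-2-[(1S,6R)-3-methyl-6-(prop-1-en-2-yl)cyclohex-2-en-1-yl]hex-5-en-3-ol, syn chlorohydrin | O[C@@H]([C@H](Cl)C=C)C(C)(C)[C@H]1C=C(C)CC[C@H]1C(C)=C | intermediate
11 | (Z)-2-methylbut-2-enoic acid (angelic acid) | C/C=C(/C)C(=O)O | starting material
12 | (Z)-2-methylbut-2-enoic 2,4,6-trichlorobenzoic anhydride, formed in situ | C/C=C(/C)C(=O)OC(=O)c1c(Cl)cc(Cl)cc1Cl | intermediate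
13 | (3R,4R)-4-chloro-2-methyl-2-[(1S,6R)-3-methyl-6-(prop-1-en-2-yl)cyclohex-2-en-1-yl]hex-5-en-3-yl (Z)-2-methylbut-2-enoate | C/C=C(/C)C(=O)O[C@@H]([C@H](Cl)C=C)C(C)(C)[C@H]1C=C(C)CC[C@H]1C(C)=C | intermediate
14 | (4aS,6R,7R,9aR)-7-chloro-3,5,5,9-tetramethyl-2,4a,5,6,7,9a-hexahydro-1H-benzo[7]annulen-6-yl (Z)-2-methylbut-2-enoate | C/C=C(/C)C(=O)O[C@H]1[C@H](Cl)C=C(C)[C@@H]2CCC(C)=C[C@@H]2C1(C)C | intermediate
15 | (4aS,6R,7R,9aR)-7-chloro-3,5,5,9-tetramethyl-2-oxo-2,4a,5,6,7,9a-hexahydro-1H-benzo[7]annulen-6-yl (Z)-2-methylbut-2-enoate | C/C=C(/C)C(=O)O[C@H]1[C@H](Cl)C=C(C)[C@@H]2CC(=O)C(C)=C[C@@H]2C1(C)C | intermediate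
16 | (Z)-2-methylbut-2-en-1-ol (angelyl alcohol) | C/C=C(/C)CO | intermediate
17 | [(2S,3R)-2,3-dimethyloxiran-2-yl]methanol | OC[C@]1(C)O[C@@H]1C | intermediate
18 | (2R,3R)-2,3-dimethyloxirane-2-carboxylic acid (epoxyangelic acid) | OC(=O)[C@]1(C)O[C@@H]1C | intermediate
19 | silver (2R,3R)-2,3-dimethyloxirane-2-carboxylate, formed in situ | [Ag+].[O-]C(=O)[C@]1(C)O[C@@H]1C | intermediate
20 | cis-fused 2-[(Z)-but-2-en-2-yl]-1,3-dioxolan-2-ylium ion spanning C6–O and C7–O of the bicyclic enone (6R,7S), formed in situ | C/C=C(/C)C3=[O+][C@H]4C=C(C)[C@@H]2CC(=O)C(C)=C[C@@H]2C(C)(C)[C@H]4O3 | intermediate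
21 | (4aS,6R,7R,9aR)-3,5,5,9-tetramethyl-6-{[(Z)-2-methylbut-2-enoyl]oxy}-2-oxo-2,4a,5,6,7,9a-hexahydro-1H-benzo[7]annulen-7-yl (2R,3R)-2,3-dimethyloxirane-2-carboxylate | C/C=C(/C)C(=O)O[C@H]1[C@H](OC(=O)[C@]2(C)O[C@@H]2C)C=C(C)[C@@H]2CC(=O)C(C)=C[C@@H]2C1(C)C | target

Total step count: 10. Longest linear sequence: 7 (steps 1–6 and 10).

**Three steps most likely to fail**

Step 10 is the new step. The risks are proton loss from ion 20 to a triene, Z-to-E drift of the angelate while it carries positive charge, and capture of 20 at its acyl carbon. The fallback uses only known chemistry, sets out from chlorohydrin 10 and comes back at target 21. K2CO3 in MeOH closes 10 to the cis-vinyl epoxide (2R,3S)-2-{2-[(1S,6R)-3-methyl-6-(prop-1-en-2-yl)cyclohex-2-en-1-yl]propan-2-yl}-3-vinyloxirane F1. Ring-closing metathesis as in step 5 gives the bicyclic vinyl epoxide (4aS,6R,7S,9aR)-6,7-epoxy-3,5,5,9-tetramethyl-2,4a,5,6,7,9a-hexahydro-1H-benzo[7]annulene F2. Acid 18 opens F2 at the allylic C7 with inversion (SN2 acidolysis of a cyclic vinyl epoxide) to the hydroxy ester (4aS,6R,7R,9aR)-6-hydroxy-3,5,5,9-tetramethyl-2,4a,5,6,7,9a-hexahydro-1H-benzo[7]annulen-7-yl (2R,3R)-2,3-dimethyloxirane-2-carboxylate F3. Base-free mixed-anhydride angeloylation as in step 4 gives the 2-deoxo diester (4aS,6R,7R,9aR)-3,5,5,9-tetramethyl-6-{[(Z)-2-methylbut-2-enoyl]oxy}-2,4a,5,6,7,9a-hexahydro-1H-benzo[7]annulen-7-yl (2R,3R)-2,3-dimethyloxirane-2-carboxylate F4. The CrO3/3,5-dimethylpyrazole oxidation of step 6 then gives 21.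

Step 6 may lack site selectivity: oxygen may be delivered at C4 with allylic transposition, or the tertiary C9a–H may be attacked. The fallback sets out from 14 and comes back at 15. It replaces direct C–H to C=O oxidation by an ene/[2,3] hydroxylation followed by alcohol oxidation. SeO2 (cat.)/t-BuOOH attacks the ring methylene at the more substituted end of C3=C4 and gives the allylic alcohol (4aS,6R,7R,9aR)-7-chloro-2-hydroxy-3,5,5,9-tetramethyl-2,4a,5,6,7,9a-hexahydro-1H-benzo[7]annulen-6-yl (Z)-2-methylbut-2-enoate F5 as a mixture of C2 epimers. Dess–Martin periodinane converts F5 into 15.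

Step 5 closes a trisubstituted cycloheptene onto an isopropenyl group next to a secondary allylic chloride and a bulky ester, so closure may be slow. The fallback sets out from 10 and comes back at 14, with ring formation and acylation in reverse order. Metathesis of the free, less encumbered chlorohydrin 10 gives the bicyclic chlorohydrin (4aS,6R,7R,9aR)-7-chloro-3,5,5,9-tetramethyl-2,4a,5,6,7,9a-hexahydro-1H-benzo[7]annulen-6-ol F6. F6 is then esterified with mixed anhydride 12 as in step 4 to give 14.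

**Further compounds**
F1 | step 10 | (2R,3S)-2-{2-[(1S,6R)-3-methyl-6-(prop-1-en-2-yl)cyclohex-2-en-1-yl]propan-2-yl}-3-vinyloxirane | C=C[C@@H]1O[C@@H]1C(C)(C)[C@H]2C=C(C)CC[C@H]2C(C)=C
F2 | step 10 | (4aS,6R,7S,9aR)-6,7-epoxy-3,5,5,9-tetramethyl-2,4a,5,6,7,9a-hexahydro-1H-benzo[7]annulene | O1[C@H]2[C@@H]1C=C(C)[C@@H]3CCC(C)=C[C@@H]3C2(C)C
F3 | step 10 | (4aS,6R,7R,9aR)-6-hydroxy-3,5,5,9-tetramethyl-2,4a,5,6,7,9a-hexahydro-1H-benzo[7]annulen-7-yl (2R,3R)-2,3-dimethyloxirane-2-carboxylate | O[C@H]1[C@H](OC(=O)[C@]2(C)O[C@@H]2C)C=C(C)[C@@H]2CCC(C)=C[C@@H]2C1(C)C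
F4 | step 10 | (4aS,6R,7R,9aR)-3,5,5,9-tetramethyl-6-{[(Z)-2-methylbut-2-enoyl]oxy}-2,4a,5,6,7,9a-hexahydro-1H-benzo[7]annulen-7-yl (2R,3R)-2,3-dimethyloxirane-2-carboxylate | C/C=C(/C)C(=O)O[C@H]1[C@H](OC(=O)[C@]2(C)O[C@@H]2C)C=C(C)[C@@H]2CCC(C)=C[C@@H]2C1(C)C
F5 | step 6 | (4aS,6R,7R,9aR)-7-chloro-2-hydroxy-3,5,5,9-tetramethyl-2,4a,5,6,7,9a-hexahydro-1H-benzo[7]annulen-6-yl (Z)-2-methylbut-2-enoate, C2 epimers | C/C=C(/C)C(=O)O[C@H]1[C@H](Cl)C=C(C)[C@@H]2CC(O)C(C)=C[C@@H]2C1(C)C
F6 | step 5 | (4aS,6R,7R,9aR)-7-chloro-3,5,5,9-tetramethyl-2,4a,5,6,7,9a-hexahydro-1H-benzo[7]annulen-6-ol | O[C@H]1[C@H](Cl)C=C(C)[C@@H]2CCC(C)=C[C@@H]2C1(C)C
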